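**Remarks on the chemistry (assumptions)**

- Numbering (daucane) is used for all bicyclic compounds: ring A = C1–C5. Ring B = C1, C5, C6, C9, C10 in the diquinanes and C1, C5, C6, C7, C8, C9, C10 in the hydroazulenes.
- The stereodescriptors of 18 and 22 were checked atom by atom against 32 (C1, C2, C4, C5 identical, ring fusion cis). No configuration needed correcting.
- Three design changes are made relative to a trimethylsilyl enol ether / ethyl ester version of the ring expansion. The enol ether is TBS (resists silyl transfer with a slow ynoate). The ester is allyl (neutral decarboxylation at room temperature). The C4 silyl group is removed before the C6 reduction so that the free C4–OH can deliver the hydride.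
- C6 of 9, 10, 11, 12, 14, 15 and 16 is formed as an epimer mixture, is carried as such and disappears at ketone 17; its SMILES are left open. C7 of 23 is a labile β-keto ester centre and is also left open.

## Structural features

The target is a cis-fused hydroazulene: a cyclopentane (C1–C5) and a cycloheptene (C1, C5–C10, C8=C9 with a methyl on C8) share the C1–C5 bond. Four contiguous stereocentres sit on the five-membered ring: quaternary C1 (methyl), C2 (angelate), C4 (tertiary carbinol with isopropyl) and the ring-fusion methine C5. C6 (trimethoxybenzoate) follows directly on the seven-membered ring. O2 and O4 lie on the face of ring A that carries ring B, opposite to the angular methyl and H5; O6 is cis to H5. The fragile groups are the (Z)-2-methylbut-2-enoate (Z→E isomerisation, conjugate addition) and the C4–OH/C6–O 1,3-pair, which at the C6 ketone stage is a tertiary aldol open to retro-aldol cleavage and dehydration. The C8=C9 alkene is also at risk, because at the ketone stage it is β,γ to C6 and can slip into conjugation. Two different esters must be placed on two hindered secondary hydroxyls beside a free tertiary one. The real difficulty is the seven-membered ring with oxygen at C6, methyl at C8 and the alkene exactly at C8=C9, directly beside the crowded C1/C4/C5 array, together with the C6 configuration. The key step exploits the fact that C6–C7–C8(CH3)=C9 is a but-2-ynoate unit inserted into the C6–C9 bond of a cyclopentanone (ring C1, C5, C6, C9, C10). All ring-A stereocentres can therefore be set on a rigid cis-bicyclo[3.3.0]octane before the ring is enlarged.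

## Logic of the disconnections

32 ⇒ 28 + 31 (from 29 and 30). The C2–O acyl bond is cut first because the Z-enoate is the most fragile group and should see no further chemistry. The forward step must acylate a hindered secondary hydroxyl beside a free tertiary one without Z→E isomerisation.

28 ⇒ 27. The O2–Si bond is re-formed in retrosynthesis. The silyl ether is what keeps C2–OH apart from C6–OH, so it must come off without touching the aryl ester, the tertiary alcohol or the alkene.

27 ⇒ 25 + 26. The C6–O acyl bond is cut. This removes the aromatic ester and leaves a 1,3-diol in which only the secondary hydroxyl should react.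

25 ⇒ 24. The C6–H bond is cut (retro-reduction). The C6 stereocentre is reduced to a carbonyl and the forward hydride must enter from the side of C4, which the free C4–OH can enforce.

24 ⇒ 23. A C7–carboxyl bond is added back. The ester is the activating group of the two-carbon unit; its forward removal must be neutral so that C8=C9 stays out of conjugation and the tertiary aldol survives.

23 ⇒ 22. The O6–Si (enol) and O4–Si bonds are re-formed. Forward, both must be cleaved while O2–Si stays.

22 ⇒ 18 + 20. The C6–C7 and C8–C9 bonds are cut and the C6–C9 bond is restored. The seven-membered ring collapses to a diquinane enol ether and a four-carbon ynoate, which is the largest single simplification of the route. The forward step needs C9 to bond to the ynoate β-carbon and the fused cyclobutene to open.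

20 ⇒ 19 + 2. The ester C–O bond is cut. Both pieces are commercial and the allyl group is chosen for its later palladium-mediated removal.

18 ⇒ 17. The enol O6–Si bond is cut. Forward, enolisation must go toward C9 and not C5.

17 ⇒ 16. The C6 carbonyl is traced back to a carbinol. C6 must be an alcohol (masked) while the C4 ketone is used.

16 ⇒ 15. The O6–benzyl bond is re-formed. The ether must leave oxidatively in the presence of two silyl ethers.

15 ⇒ 14. The O4–Si bond is cut. The silyl group exists only to block retro-aldol cleavage in the base and Lewis-acid steps.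

14 ⇒ 12 + 13. The C4–isopropyl bond is cut. C4 becomes a ketone on a cis-bicyclo[3.3.0]octane whose convex face should direct the incoming nucleophile. The forward step must avoid enolisation and β-hydride reduction.

12 ⇒ 11. The C4 carbonyl is traced back to a carbinol.

11 ⇒ 10. The C4–O and C5–H bonds are cut (retro-hydroboration). The oxygen at C4 and the ring-fusion hydrogen come from one alkene; boron must go to C4.

10 ⇒ 9. The O6–benzyl bond is cut.

9 ⇒ 8. The C5–C6 bond is cut. Ring B opens to a monocyclic enol triflate with an aldehyde side chain. The forward closure must be chemoselective for the aldehyde and form a five-membered ring at a hindered alkenyl carbon.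

8 ⇒ 7. The aldehyde is traced back to a primary alcohol.

7 ⇒ 6. The C6–O bond is cut (retro-hydroboration of the terminal alkene). The borane must ignore the enol triflate.

6 ⇒ 5. The C5–O triflate bond is cut. The ketone has only one enolisable side, so regiochemistry is automatic.

5 ⇒ 4. The O2–Si bond is cut.

4 ⇒ 3. The C2–H bond is cut. Both C1 and C2 are traced to an achiral dione; the forward reduction must choose one of two enantiotopic carbonyls and one face.

3 ⇒ 1 + 2. The C1–C10 bond is cut, leaving a commercial dione and a commercial three-carbon electrophile that later supplies C10, C9 and C6.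

## Other disconnections considered

**Alternative 1:** decalin-to-hydroazulene semipinacol shift. The cut is the C1–C5 bond, restored as C1–C6. Forward, the trans-decalin hydroxy mesylate A1 would ionise at C5 while the C1–C6 bond, antiperiplanar to the equatorial leaving group, migrates; the C6 hydroxyl pushes and becomes the ketone of the cis-fused hydroazulenone bis-ketal A2.
- In favour: A1 should be reachable in a handful of scalable steps from a proline-catalysed Robinson annulation, and the shift transfers the C1 quaternary centre with retention and sets C5 by inversion. On core-building step economy and on mechanistic reliability of the ring-forming step this alternative is better than the chosen plan, which needs 17 steps to reach 22.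
- Against: A2 carries C4 as a bare methylene. Oxygen and isopropyl at C4 would have to be introduced late, next to the ring fusion, on a flexible hydroazulene where facial control is weaker than on the diquinane 12. The C8 ketone must also become C8(CH3)=C9 without forming the C7=C8 isomer, and the C2 and C6 carbinol configurations are still open.
- Comparison: equal to the chosen plan at C1/C5, weaker at C2, C4, C6 and the alkene position. Its short start would probably be used up by the late redox and C–C steps.

**Alternative 2:** oxidopyrylium (5+2) cycloaddition with bridge excision. The cuts are C1–C5 and C9–C10. Forward, the acetoxypyranone A3 would lose acetate to a 3-oxidopyrylium that adds to its tethered 1,1-disubstituted alkene to give the oxa-bridged enone A4.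
- In favour: two rings and two C–C bonds in one step, with the C6 ketone and C8 methyl in place. In bonds and rings formed per step it is better than the chosen key step, which makes one ring.
- Against: the pyrylium carbon C5 carries the fully substituted C4 directly and the alkene terminus becomes quaternary C1, so the cycloaddition is sterically demanding. In A4 the oxygen bridge at C5 is cis to C10, so the carbocycle is trans-fused; after C5–O cleavage the C5 configuration would rest on an enolate protonation whose outcome is not secured. The C9 oxygen must be removed and the C7=C8 enone alkene moved to C8=C9. The C2 and C4 stereocentres of A3 would have to be made by acyclic stereocontrol, including the tertiary carbinol.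
- Comparison: the chosen plan sets every ring-A stereocentre on a rigid bicycle and needs no bridge removal. Alternative 2 is more convergent at the key step but heavier before and after it.

**Alternative 3:** Mukaiyama aldol–Sakurai bicyclisation. The cuts are C4–C5 and C6–C7. Forward, a Lewis acid would make the enol silane of the branched chain A5 add to the chelated C4 ketone, and the liberated C6 oxocarbenium would be trapped by the allylsilane to give the diol A6.
- In favour: both rings, two C–C bonds and C4, C5, C6 in one operation; the alkene arrives regiospecifically at C8=C9 through the SE2′ step; the tertiary carbinol forms without a Grignard addition to a hindered ketone and without a C6 protecting group. On step economy after the key step and on alkene placement it is better than the chosen plan.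
- Against: C6 is expected as the epimer, so an inversion on a hindered homoallylic carbinol is needed. The seven-membered closure competes with protodesilylation and with retro-aldol of the first adduct. A5 holds the quaternary stereocentre C1 with three different functionalised arms and needs a substantial asymmetric synthesis of its own.
- Comparison: mechanistically it is the more ambitious cascade and probably the shorter route if it works. The chosen plan is longer but each bond-forming event is separately controlled, and the C6 configuration is set directly by hydroxyl-directed reduction.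

Key step: step 17

## Route

Step 1
Reactants: 1 2-methylcyclopentane-1,3-dione; 2 allyl bromide
Product: 3 2-allyl-2-methylcyclopentane-1,3-dione
Conditions: 1 M NaOH (aq), rt
Reagents that add atoms: none
Why: C-alkylation of the stabilised dione enolate with an allylic halide in water forms C1–C10; the minor O-allyl enol ether is removed on work-up. Reaction type: enolate C-alkylation.

Step 2
Reactants: 3 2-allyl-2-methylcyclopentane-1,3-dione
Product: 4 (2S,3S)-2-allyl-3-hydroxy-2-methylcyclopentan-1-one (OH cis to allyl)
Conditions: baker's yeast, sucrose, H2O, 30 °C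
Reagents that add atoms: none
Why: Enzymatic desymmetrising reduction; the yeast reductases should reduce one enantiotopic carbonyl with hydride entering anti to the allyl group, which fixes C1 and C2 together as the (2S,3S) ketol. The cofactor is recycled by fermentation of the sugar.

Step 3
Reactants: 4 (2S,3S)-2-allyl-3-hydroxy-2-methylcyclopentan-1-one
Product: 5 (2S,3S)-2-allyl-3-(tert-butyldimethylsilyloxy)-2-methylcyclopentan-1-one
Conditions: TBSCl, imidazole, DMF, rt
Reagents that add atoms: tert-butyldimethylsilyl chloride, CC(C)(C)[Si](C)(C)Cl
Why: Standard silylation of a secondary alcohol; the TBS ether marks C2–OH for the whole route.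

Step 4
Reactants: 5 (2S,3S)-2-allyl-3-(tert-butyldimethylsilyloxy)-2-methylcyclopentan-1-one
Product: 6 (4S,5S)-5-allyl-4-(tert-butyldimethylsilyloxy)-5-methylcyclopent-1-en-1-yl trifluoromethanesulfonate
Conditions: KHMDS, THF, −78 °C; PhNTf2, −78 °C → rt
Reagents that add atoms: N-phenylbis(trifluoromethanesulfonimide), O=S(=O)(N(c1ccccc1)S(=O)(=O)C(F)(F)F)C(F)(F)F
Why: C1 is quaternary, so the ketone can enolise only toward C4; O-triflation of the potassium enolate should give a single enol triflate.

Step 5
Reactants: 6 enol triflate
Product: 7 (4S,5S)-4-(tert-butyldimethylsilyloxy)-5-(3-hydroxypropyl)-5-methylcyclopent-1-en-1-yl trifluoromethanesulfonate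
Conditions: 9-BBN, THF, 0 °C → rt; NaBO3·4H2O, H2O, rt
Reagents that add atoms: sodium perborate, [Na+].[Na+].O[B-]1(O)OO[B-](O)(O)OO1
Why: Hydroboration–oxidation; 9-BBN adds anti-Markovnikov to the monosubstituted alkene much faster than to the electron-poor trisubstituted enol triflate, and perborate oxidises the borane without hydrolysing the triflate.

Step 6
Reactants: 7 primary alcohol
Product: 8 (4S,5S)-4-(tert-butyldimethylsilyloxy)-5-methyl-5-(3-oxopropyl)cyclopent-1-en-1-yl trifluoromethanesulfonate
Conditions: Dess–Martin periodinane, NaHCO3, CH2Cl2, 0 °C → rt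
Reagents that add atoms: none
Why: Dess–Martin oxidation of a primary alcohol to the aldehyde under buffered, non-epimerising conditions.

Step 7
Reactants: 8 aldehyde enol triflate
Product: 9 2-(tert-butyldimethylsilyloxy)-1-methylbicyclo[3.3.0]oct-4-en-6-ol (daucane numbering; C4=C5 at the ring fusion; OTBS cis to C10; C6 epimers)
Conditions: CrCl2 (5 equiv), NiCl2 (5 mol%), DMF, rt
Reagents that add atoms: none
Why: Nozaki–Hiyama–Kishi cyclisation; nickel inserts into the C5–OTf bond, the alkenylchromium formed by transmetalation adds to the tethered aldehyde in a 5-exo-trig closure and forms C5–C6. The C6 configuration is not controlled and is removed later.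

Step 8
Reactants: 9 bicyclic allylic alcohol
Product: 10 6-(4-methoxybenzyloxy)-2-(tert-butyldimethylsilyloxy)-1-methylbicyclo[3.3.0]oct-4-ene
Conditions: NaH, PMBCl, Bu4NI (cat.), THF/DMF, 0 °C → rt
Reagents that add atoms: 4-methoxybenzyl chloride, COc1ccc(CCl)cc1
Why: Williamson etherification; the PMB ether should survive borane, peroxide, the Grignard step and silyl triflate, and leaves oxidatively.

Step 9
Reactants: 10 PMB ether
Product: 11 cis-fused 6-(4-methoxybenzyloxy)-2-(tert-butyldimethylsilyloxy)-1-methylbicyclo[3.3.0]octan-4-ol (4-OH and 5-H on the face of the C1 methyl)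
Conditions: BH3·THF, THF, 0 °C → rt; 3 M NaOH, 30% H2O2, 0 °C → rt
Reagents that add atoms: hydrogen peroxide, OO
Why: Hydroboration–oxidation; boron goes to C4 (less substituted and remote from the allylic oxygen) and hydrogen to C5 by syn addition, and addition on the methyl face is expected because the other face would create a trans-fused bicyclo[3.3.0]octane. Any trans-fused material converges at 12.

Step 10
Reactants: 11 C4 alcohol
Product: 12 cis-fused 6-(4-methoxybenzyloxy)-2-(tert-butyldimethylsilyloxy)-1-methylbicyclo[3.3.0]octan-4-one
Conditions: Dess–Martin periodinane, NaHCO3, CH2Cl2, rt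
Reagents that add atoms: none
Why: Dess–Martin oxidation; C5 is now α to the ketone and rests in the strongly favoured cis ring fusion.

Step 11
Reactants: 12 C4 ketone; 13 isopropylmagnesium chloride
Product: 14 cis-fused 4-isopropyl-6-(4-methoxybenzyloxy)-2-(tert-butyldimethylsilyloxy)-1-methylbicyclo[3.3.0]octan-4-ol (isopropyl on the convex face cis to H5; OH on the concave face)
Conditions: LaCl3·2LiCl, THF, rt; then 13, 0 °C
Reagents that add atoms: none
Why: Lanthanum-mediated Grignard 1,2-addition, which suppresses enolisation and β-hydride reduction; attack on the convex face of the cis-bicyclo[3.3.0]octanone, away from ring B and the endo C2–OTBS, sets C4 with OH on the concave face.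

Step 12
Reactants: 14 tertiary alcohol
Product: 15 4-O-triethylsilyl ether of 14
Conditions: TESOTf, 2,6-lutidine, CH2Cl2, −78 °C → rt
Reagents that add atoms: triethylsilyl trifluoromethanesulfonate, CC[Si](CC)(CC)OS(=O)(=O)C(F)(F)F
Why: Silyl triflate silylation of a hindered tertiary alcohol; the TES ether blocks retro-aldol cleavage of the C4–C5 bond in the base and Lewis-acid steps ahead.

Step 13
Reactants: 15 TES ether
Product: 16 cis-fused 4-isopropyl-2-(tert-butyldimethylsilyloxy)-4-(triethylsilyloxy)-1-methylbicyclo[3.3.0]octan-6-ol
Conditions: DDQ, CH2Cl2/pH 7 buffer, 0 °C → rt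
Reagents that add atoms: none
Why: Oxidative cleavage of the PMB ether by DDQ; buffered conditions should leave both silyl ethers intact.

Step 14
Reactants: 16 C6 alcohol
Product: 17 cis-fused 4-isopropyl-2-(tert-butyldimethylsilyloxy)-4-(triethylsilyloxy)-1-methylbicyclo[3.3.0]octan-6-one
Conditions: Dess–Martin periodinane, NaHCO3, CH2Cl2, rt
Reagents that add atoms: none
Why: Dess–Martin oxidation; both C6 epimers converge on one ketone, and neutral conditions avoid β-elimination of the C4 silyl ether.

Step 15
Reactants: 17 diquinane ketone
Product: 18 6-(tert-butyldimethylsilyloxy)-4-isopropyl-2-(tert-butyldimethylsilyloxy)-4-(triethylsilyloxy)-1-methylbicyclo[3.3.0]oct-6(9)-ene (silyl enol ether C6=C9)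
Conditions: LDA, THF, −78 °C; TBSOTf, −78 → 0 °C
Reagents that add atoms: tert-butyldimethylsilyl trifluoromethanesulfonate, CC(C)(C)[Si](C)(C)OS(=O)(=O)C(F)(F)F
Why: Kinetic enolisation; LDA should remove a C9 methylene proton and not the C5 methine buried between two fully substituted carbons, and O-silylation fixes the C6=C9 enol ether as a robust TBS derivative.

Step 16
Reactants: 19 but-2-ynoic acid; 2 allyl bromide
Product: 20 allyl but-2-ynoate
Conditions: K2CO3, DMF, rt
Reagents that add atoms: none
Why: SN2 alkylation of the carboxylate; the allyl ester is chosen so that the carboxyl can later be removed with palladium under neutral conditions.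

Step 17
Reactants: 18 silyl enol ether; 20 allyl but-2-ynoate
Product: 22 allyl 6-(tert-butyldimethylsilyloxy)-4-isopropyl-2-(tert-butyldimethylsilyloxy)-4-(triethylsilyloxy)-1,8-dimethyl-cis-hydroazulene-6,8-diene-7-carboxylate, via siloxy cyclobutene 21 (not isolated)
Conditions: EtAlCl2 (1.5 equiv), CH2Cl2, −78 → 0 °C; Et3N, aq. NaHCO3; then PhMe, 80 °C
Reagents that add atoms: none
Why: EtAlCl2 binds the ester carbonyl of 20, the enol carbon C9 of 18 adds to the alkyne β-carbon C8 (Michael polarity), and a silyloxocarbenium ion at C6 with an aluminium allenoate results. The allenoate α-carbon C7 then closes onto C6 (4-exo-trig on the C6=O+ bond) to give the bicyclo[3.2.0] cyclobutene 21; the bulky TBS group disfavours silyl transfer to the allenoate, which would otherwise leak to an open-chain Michael adduct. This is the known Lewis-acid [2+2] cycloaddition of silyl enol ethers with acetylenic esters. On warming, the donor–acceptor cyclobutene opens by cleavage of the C6–C9 σ-bond shared with the five-membered ring, pushed by the siloxy group at C6 and pulled by the vinylogous ester at C9 (a polar, formally electrocyclic 4π opening). The seven-membered ring thus arises by merging the four- and five-membered rings, not by an end-to-end closure. C6 and C9 of 21 form cis on the convex face but both are sp2 in 22, so no stereocentre is created and C1, C2, C4 and C5 are untouched. Regiochemistry rests on the C6=C9 enol ether fixed in step 15 and on the polarity of the ynoate; the allyl ester and the silyl ethers are spectators.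

Step 18
Reactants: 22 siloxy diene ester
Product: 23 allyl 4-hydroxy-4-isopropyl-2-(tert-butyldimethylsilyloxy)-1,8-dimethyl-6-oxo-cis-hydroazul-8-ene-7-carboxylate (keto–enol mixture)
Conditions: HF·pyridine, pyridine, THF, 0 °C → rt
Reagents that add atoms: none
Why: Buffered fluoride desilylation; the enol silyl ether of a β-keto ester and the TES ether should be cleaved well before the hindered secondary TBS ether at C2.

Step 19
Reactants: 23 β-keto allyl ester
Product: 24 4-hydroxy-4-isopropyl-2-(tert-butyldimethylsilyloxy)-1,8-dimethyl-cis-hydroazul-8-en-6-one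
Conditions: Pd(OAc)2 (5 mol%), PPh3, HCO2H, Et3N, THF, rt
Reagents that add atoms: none
Why: Tsuji deallylation–decarboxylation; Pd(0) forms a π-allyl complex that formate reduces to propene, and the β-keto acid loses CO2 at room temperature. The resulting dienol should be protonated at C7 (the α-carbon), which leaves the alkene at C8=C9.

Step 20
Reactants: 24 β-hydroxy ketone
Product: 25 4-isopropyl-2-(tert-butyldimethylsilyloxy)-1,8-dimethyl-cis-hydroazul-8-ene-4,6-diol (6-OH cis to H5, as in the target)
Conditions: Me4NBH(OAc)3, MeCN/AcOH, −30 °C
Reagents that add atoms: none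
Why: Evans–Saksena hydroxyl-directed reduction; the C4 alkoxyborohydride delivers hydride intramolecularly to the face of C6=O that faces C4, so H6 ends syn to C4 and O6 cis to H5. The reagent does not reduce undirected ketones, so no background pathway to the epimer is expected.

Step 21
Reactants: 25 diol; 26 3,4,5-trimethoxybenzoyl chloride
Product: 27 6-O-(3,4,5-trimethoxybenzoyl) ester of 25
Conditions: Et3N, DMAP (cat.), CH2Cl2, 0 °C → rt
Reagents that add atoms: none
Why: DMAP-catalysed acylation; only the secondary C6–OH should react, the hindered tertiary C4–OH being inert under these conditions.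

Step 22
Reactants: 27 C6 ester
Product: 28 4-isopropyl-1,8-dimethyl-6-(3,4,5-trimethoxybenzoyloxy)-cis-hydroazul-8-ene-2,4-diol
Conditions: 48% aq. HF, MeCN, 0 °C → rt
Reagents that add atoms: none
Why: Acidic fluoride cleavage of the secondary TBS ether; non-basic conditions avoid ester hydrolysis and acyl migration.

Step 23
Reactants: 28 C2 alcohol; 29 angelic acid; 30 2,4,6-trichlorobenzoyl chloride
Product: 32 target CNP0112256.1, via angeloyl trichlorobenzoyl mixed anhydride 31 (not isolated)
Conditions: 29, 30, Et3N, PhMe, rt; then 28, 80 °C
Reagents that add atoms: none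
Why: Yamaguchi esterification through the mixed anhydride; omitting a nucleophilic catalyst should suppress Z→E isomerisation, and the tertiary C4–OH should not compete with the secondary C2–OH.

## Compound list

1 | 2-methylcyclopentane-1,3-dione | CC1C(=O)CCC1=O | starting material
2 | allyl bromide | C=CCBr | starting material
3 | 2-allyl-2-methylcyclopentane-1,3-dione | C=CCC1(C)C(=O)CCC1=O | intermediate
4 | (2S,3S)-2-allyl-3-hydroxy-2-methylcyclopentan-1-one | O[C@H]1CCC(=O)[C@@]1(C)CC=C | intermediate
5 | (2S,3S)-2-allyl-3-(tert-butyldimethylsilyloxy)-2-methylcyclopentan-1-one | CC(C)(C)[Si](C)(C)O[C@H]1CCC(=O)[C@@]1(C)CC=C | intermediate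
6 | (4S,5S)-5-allyl-4-(tert-butyldimethylsilyloxy)-5-methylcyclopent-1-en-1-yl triflate | CC(C)(C)[Si](C)(C)O[C@H]1CC=C(OS(=O)(=O)C(F)(F)F)[C@@]1(C)CC=C | intermediate
7 | (4S,5S)-4-(tert-butyldimethylsilyloxy)-5-(3-hydroxypropyl)-5-methylcyclopent-1-en-1-yl triflate | CC(C)(C)[Si](C)(C)O[C@H]1CC=C(OS(=O)(=O)C(F)(F)F)[C@@]1(C)CCCO | intermediate
8 | (4S,5S)-4-(tert-butyldimethylsilyloxy)-5-methyl-5-(3-oxopropyl)cyclopent-1-en-1-yl triflate | CC(C)(C)[Si](C)(C)O[C@H]1CC=C(OS(=O)(=O)C(F)(F)F)[C@@]1(C)CCC=O | intermediate
9 | 2-(TBSO)-1-methylbicyclo[3.3.0]oct-4-en-6-ol (C6 epimers) | CC(C)(C)[Si](C)(C)O[C@H]1CC=C2C(O)CC[C@@]12C | intermediate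
10 | 6-(PMBO)-2-(TBSO)-1-methylbicyclo[3.3.0]oct-4-ene (C6 epimers) | CC(C)(C)[Si](C)(C)O[C@H]1CC=C2C(OCc3ccc(OC)cc3)CC[C@@]12C | intermediate
11 | cis-fused 6-(PMBO)-2-(TBSO)-1-methylbicyclo[3.3.0]octan-4-ol | CC(C)(C)[Si](C)(C)O[C@H]1C[C@H](O)[C@H]2C(OCc3ccc(OC)cc3)CC[C@@]12C | intermediate
12 | cis-fused 6-(PMBO)-2-(TBSO)-1-methylbicyclo[3.3.0]octan-4-one | CC(C)(C)[Si](C)(C)O[C@H]1CC(=O)[C@H]2C(OCc3ccc(OC)cc3)CC[C@@]12C | intermediate
13 | isopropylmagnesium chloride | CC(C)[Mg]Cl | starting material
14 | cis-fused 4-isopropyl-6-(PMBO)-2-(TBSO)-1-methylbicyclo[3.3.0]octan-4-ol | CC(C)(C)[Si](C)(C)O[C@H]1C[C@](O)(C(C)C)[C@H]2C(OCc3ccc(OC)cc3)CC[C@@]12C | intermediate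
15 | 4-O-TES ether of 14 | CC(C)(C)[Si](C)(C)O[C@H]1C[C@](O[Si](CC)(CC)CC)(C(C)C)[C@H]2C(OCc3ccc(OC)cc3)CC[C@@]12C | intermediate
16 | cis-fused 4-isopropyl-2-(TBSO)-4-(TESO)-1-methylbicyclo[3.3.0]octan-6-ol | CC(C)(C)[Si](C)(C)O[C@H]1C[C@](O[Si](CC)(CC)CC)(C(C)C)[C@H]2C(O)CC[C@@]12C | intermediate
17 | cis-fused 4-isopropyl-2-(TBSO)-4-(TESO)-1-methylbicyclo[3.3.0]octan-6-one | CC(C)(C)[Si](C)(C)O[C@H]1C[C@](O[Si](CC)(CC)CC)(C(C)C)[C@H]2C(=O)CC[C@@]12C | intermediate
18 | C6=C9 TBS enol ether of 17 | CC(C)(C)[Si](C)(C)O[C@H]1C[C@](O[Si](CC)(CC)CC)(C(C)C)[C@H]2C(O[Si](C)(C)C(C)(C)C)=CC[C@@]12C | intermediate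
19 | but-2-ynoic acid | CC#CC(=O)O | starting material
20 | allyl but-2-ynoate | CC#CC(=O)OCC=C | intermediate
21 | siloxy cyclobutene (bicyclo[3.2.0] unit fused on the convex face of ring B; not isolated) | CC(C)(C)[Si](C)(C)O[C@H]1C[C@](O[Si](CC)(CC)CC)(C(C)C)[C@H]2[C@]3(O[Si](C)(C)C(C)(C)C)C(C(=O)OCC=C)=C(C)[C@@H]3C[C@@]12C | intermediate
22 | allyl 6-(TBSO)-hydroazulene-6,8-diene-7-carboxylate with 2-OTBS and 4-OTES | CC(C)(C)[Si](C)(C)O[C@H]1C[C@](O[Si](CC)(CC)CC)(C(C)C)[C@H]2C(O[Si](C)(C)C(C)(C)C)=C(C(=O)OCC=C)C(C)=CC[C@@]12C | intermediate
23 | allyl 4-hydroxy-6-oxo-hydroazul-8-ene-7-carboxylate with 2-OTBS | CC(C)(C)[Si](C)(C)O[C@H]1C[C@](O)(C(C)C)[C@H]2C(=O)C(C(=O)OCC=C)C(C)=CC[C@@]12C | intermediate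
24 | 4-hydroxy-4-isopropyl-2-(TBSO)-1,8-dimethyl-cis-hydroazul-8-en-6-one | CC(C)(C)[Si](C)(C)O[C@H]1C[C@](O)(C(C)C)[C@H]2C(=O)CC(C)=CC[C@@]12C | intermediate
25 | 4-isopropyl-2-(TBSO)-1,8-dimethyl-cis-hydroazul-8-ene-4,6-diol | CC(C)(C)[Si](C)(C)O[C@H]1C[C@](O)(C(C)C)[C@H]2[C@H](O)CC(C)=CC[C@@]12C | intermediate
26 | 3,4,5-trimethoxybenzoyl chloride | COc1cc(C(=O)Cl)cc(OC)c1OC | starting material
27 | 6-O-(3,4,5-trimethoxybenzoyl) ester of 25 | CC(C)(C)[Si](C)(C)O[C@H]1C[C@](O)(C(C)C)[C@H]2[C@H](OC(=O)c3cc(OC)c(OC)c(OC)c3)CC(C)=CC[C@@]12C | intermediate
28 | 6-(3,4,5-trimethoxybenzoyloxy)-cis-hydroazul-8-ene-2,4-diol | O[C@H]1C[C@](O)(C(C)C)[C@H]2[C@H](OC(=O)c3cc(OC)c(OC)c(OC)c3)CC(C)=CC[C@@]12C | intermediate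
29 | angelic acid ((Z)-2-methylbut-2-enoic acid) | C/C=C(/C)C(=O)O | starting material
30 | 2,4,6-trichlorobenzoyl chloride | O=C(Cl)c1c(Cl)cc(Cl)cc1Cl | starting material
31 | angelic 2,4,6-trichlorobenzoic anhydride (not isolated) | C/C=C(/C)C(=O)OC(=O)c1c(Cl)cc(Cl)cc1Cl | intermediate
32 | CNP0112256.1 | C/C=C(/C)C(=O)O[C@H]1C[C@](O)(C(C)C)[C@H]2[C@H](OC(=O)c3cc(OC)c(OC)c(OC)c3)CC(C)=CC[C@@]12C | target

## Step count and least certain steps

Total step count: 23. Longest linear sequence: 22 steps (1 → 32 through steps 1–15 and 17–23); step 16 is a one-step side branch.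

**Step 17 (key step).** The β-methyl group slows both the conjugate addition and the four-ring closure, so carbon–carbon bond formation may be followed by silyl transfer or protodesilylation to an open-chain adduct instead of cyclobutene formation. The fused cyclobutene may also resist opening at a temperature at which the siloxy diene does not yet undergo [1,5]-hydrogen shifts. The Lewis acid may trigger fragmentation across C4–C5 at the oxocarbenium stage. The fallback sets out from 17 and uses the enamine version of the same ring expansion, in which a stronger donor drives the opening without a Lewis acid. Condensation of 17 with pyrrolidine (TiCl4, toluene) would give the C6=C9 pyrrolidine enamine F1. Heating F1 with 20 in acetonitrile would give the ring-expanded dienamine ester F2. Buffered aqueous acetic acid would hydrolyse it to the TES-protected β-keto allyl ester F3. Buffered HF·pyridine then removes the TES group and the route is rejoined at 23.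

**Step 7.** The alkenyl-chromium species may be protonated before it reaches the aldehyde, or nickel insertion into the hindered cyclic triflate may be too slow, so that reduction or recovery competes with ring closure. The fallback sets out from 5 and forms the C5–C6 bond with umpolung of the aldehyde. Hydroboration–oxidation of 5 would give the keto alcohol F4 and Dess–Martin oxidation the keto aldehyde F5. An N-heterocyclic-carbene-catalysed intramolecular crossed benzoin reaction would give the cis-fused ketol F6. Dehydration (SOCl2, pyridine), which can only go toward C4, would give the bicyclic enone F7. Luche reduction of F7 comes back to the route at 9.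

**Step 11.** Enolisation toward C5 with expulsion of the C6 ether, reduction of the ketone by β-hydride transfer, or loss of facial selectivity could erode the addition. The fallback sets out from 12. Addition of isopropenylmagnesium bromide with CeCl3 (an sp2 nucleophile without β-hydride) would give the isopropenyl carbinol F8. Homogeneous hydrogenation (Wilkinson's catalyst, H2), which leaves the PMB ether alone, returns to the route at 14.

**Step 18.** The C2 TBS ether may be lost together with the TES ether, or the tertiary TES ether may be cleaved incompletely. The fallback sets out from 22. Exhaustive desilylation (aq. HF, MeCN) would give the dihydroxy β-keto ester F9, whose only secondary hydroxyl is re-silylated (TBSCl, imidazole). The route is rejoined at 23.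

**Step 20.** Exchange of the hindered tertiary C4–OH onto boron may fail, in which case no hydride is delivered. The fallback sets out from 24. An external hydride (NaBH4, CeCl3, MeOH) is expected to attack from the side away from ring A and to give the 6-epi diol F10. Mitsunobu esterification of F10 with 3,4,5-trimethoxybenzoic acid (PPh3, DIAD) would invert C6 and install the ester in one operation, rejoining the route at 27.

**Step 23.** The angelate may isomerise to the tiglate during activation, or acyl transfer to the hindered C2–OH may be slow. The fallback sets out from 28. Esterification with 2-[bis(2,2,2-trifluoroethoxy)phosphoryl]propanoic acid (DCC, DMAP) would give the phosphonopropionate ester F11. A Still–Gennari olefination of F11 with acetaldehyde (KHMDS, 18-crown-6, THF, −78 °C) builds the Z-trisubstituted enoate on the substrate and arrives at 32.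

## Further compounds

F1 | step 17 | pyrrolidine enamine (C6=C9) of 17 | CC(C)(C)[Si](C)(C)O[C@H]1C[C@](O[Si](CC)(CC)CC)(C(C)C)[C@H]2C(N3CCCC3)=CC[C@@]12C
F2 | step 17 | ring-expanded dienamine ester (6-pyrrolidinyl hydroazulene-6,8-diene-7-carboxylate, allyl ester) | CC(C)(C)[Si](C)(C)O[C@H]1C[C@](O[Si](CC)(CC)CC)(C(C)C)[C@H]2C(N3CCCC3)=C(C(=O)OCC=C)C(C)=CC[C@@]12C
F3 | step 17 | TES-protected β-keto allyl ester | CC(C)(C)[Si](C)(C)O[C@H]1C[C@](O[Si](CC)(CC)CC)(C(C)C)[C@H]2C(=O)C(C(=O)OCC=C)C(C)=CC[C@@]12C
F4 | step 7 | (2S,3S)-3-(TBSO)-2-(3-hydroxypropyl)-2-methylcyclopentan-1-one | CC(C)(C)[Si](C)(C)O[C@H]1CCC(=O)[C@@]1(C)CCCO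
F5 | step 7 | (2S,3S)-3-(TBSO)-2-methyl-2-(3-oxopropyl)cyclopentan-1-one | CC(C)(C)[Si](C)(C)O[C@H]1CCC(=O)[C@@]1(C)CCC=O
F6 | step 7 | cis-fused 5-hydroxy-2-(TBSO)-1-methylbicyclo[3.3.0]octan-6-one | CC(C)(C)[Si](C)(C)O[C@H]1CC[C@@]2(O)C(=O)CC[C@@]12C
F7 | step 7 | 2-(TBSO)-1-methylbicyclo[3.3.0]oct-4-en-6-one | CC(C)(C)[Si](C)(C)O[C@H]1CC=C2C(=O)CC[C@@]12C
F8 | step 11 | cis-fused 4-isopropenyl-6-(PMBO)-2-(TBSO)-1-methylbicyclo[3.3.0]octan-4-ol | CC(C)(C)[Si](C)(C)O[C@H]1C[C@](O)(C(C)=C)[C@H]2C(OCc3ccc(OC)cc3)CC[C@@]12C
F9 | step 18 | allyl 2,4-dihydroxy-6-oxo-hydroazul-8-ene-7-carboxylate | O[C@H]1C[C@](O)(C(C)C)[C@H]2C(=O)C(C(=O)OCC=C)C(C)=CC[C@@]12C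
F10 | step 20 | 6-epi diol (6-OH trans to H5) | CC(C)(C)[Si](C)(C)O[C@H]1C[C@](O)(C(C)C)[C@H]2[C@@H](O)CC(C)=CC[C@@]12C
F11 | step 23 | 2-O-[2-(bis(2,2,2-trifluoroethoxy)phosphoryl)propanoyl] ester of 28 | CC(C(=O)O[C@H]1C[C@](O)(C(C)C)[C@H]2[C@H](OC(=O)c3cc(OC)c(OC)c(OC)c3)CC(C)=CC[C@@]12C)P(=O)(OCC(F)(F)F)OCC(F)(F)F
A1 | alternative 1 | trans-decalin 6-hydroxy 5-mesylate with C2 and C8 ethylene ketals | O1CCOC12CC[C@@H](OS(C)(=O)=O)[C@]3(O)CC4(OCCO4)CC[C@@]23C
A2 | alternative 1 | cis-fused hydroazulen-6-one 2,8-bis(ethylene ketal) | O1CCOC12CC[C@H]3C(=O)CC4(OCCO4)CC[C@@]23C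
A3 | alternative 2 | 6-acetoxy-5-methyl-2H-pyran-3(6H)-one carrying the C4–C1 alkenyl chain at C2 of the pyranone (C5/C9 epimers) | CC(=O)OC1OC(C(=O)C=C1C)[C@@](O[Si](C)(C)C)(C(C)C)C[C@H](O[Si](C)(C)C(C)(C)C)C(C)=C
A4 | alternative 2 | C5,C9-oxa-bridged hydroazul-7-en-6-one | CC(C)(C)[Si](C)(C)O[C@H]1C[C@](O[Si](C)(C)C)(C(C)C)[C@@]23O[C@@H](C[C@@]12C)C(C)=CC3=O
A5 | alternative 3 | branched chain with C4 isopropyl ketone, C2 PMB ether, C5=C6 enol silane and C9 allylsilane (enol geometry and C9 open) | COc1ccc(cc1)CO[C@@H](CC(=O)C(C)C)[C@@](C)(C=CO[Si](C)(C)C)CC([Si](C)(C)C)C(C)=C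
A6 | alternative 3 | cis-fused 2-O-PMB hydroazul-8-ene-4,6-diol, 6-epi | COc1ccc(cc1)CO[C@H]1C[C@](O)(C(C)C)[C@H]2[C@@H](O)CC(C)=CC[C@@]12C
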